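**Retrosynthetic overview**
- The bicyclo[3.2.1]octane is opened at the bond between the methyl-bearing bridgehead and the CH(CMe2OH) carbon: an enolate carbon opens an oxirane (5-exo). This five-membered carbocycle is closed last, onto the existing six-membered trione ring.
- The oxirane comes from one of two diastereotopic prenyl groups of a gem-diprenyl acyl-trione, by a peptide-peracid (metal-free) epoxidation that selects both the prenyl group and the olefin face; this fixes all three ring stereocentres.
- The gem-diprenyl trione comes from an acyl methylphloroglucinol by dearomative double C-prenylation; the six-membered ring is the starting arene ring.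
- The acyl methylphloroglucinol comes from 2-methylphloroglucinol and (R)-2-methylbutanoic acid (Friedel–Crafts); the acid comes from tiglic acid by asymmetric hydrogenation, which sets the first stereocentre.

Assumption: the target is taken as the enol tautomer written in its SMILES, and the peptide antipode that gives the (6S,2'S)-oxirane is the one used (its sense of induction is not yet known; both antipodes are equally accessible).

Peptide catalyst P (step 4): Boc-Asp-Pro-Val-NH-CH(CH3)Ph (Asp and Pro of one configuration, Val and the phenylethyl centre of the other; hand of P not drawn) with the free Asp side-chain CO2H, SMILES CC(C)(C)OC(=O)NC(CC(=O)O)C(=O)N1CCCC1C(=O)NC(C(C)C)C(=O)NC(C)c1ccccc1.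

**Route**

Step 1
Reactants: 1 tiglic acid, (E)-2-methylbut-2-enoic acid
Product: 2 (R)-2-methylbutanoic acid
Conditions: H2 (1.5 atm), Ru(OAc)2[(R)-H8-BINAP] (0.5 mol %), MeOH, 20 °C
Reagents that add atoms: none
Why: Asymmetric hydrogenation of an α,β-unsaturated acid, in which the carboxylate binds ruthenium and the (R)-diphosphine directs hydrogen to one olefin face, should give the (R)-acid in about 97% ee (recalled precedent for this ligand class), the first stereocentre, made by catalysis from achiral 1.

Step 2
Reactants: 2 (R)-2-methylbutanoic acid; 3 2-methylphloroglucinol (2-methylbenzene-1,3,5-triol)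
Product: 5 (2R)-2-methyl-1-(2,4,6-trihydroxy-3-methylphenyl)butan-1-one, via (R)-2-methylbutanoyl chloride 4 (not isolated)
Conditions: (COCl)2, DMF (cat.), CH2Cl2, 0 °C to rt; then 3, AlCl3 (4 equiv), PhNO2/CH2Cl2, 0 °C to rt; aq. HCl
Reagents that add atoms: none
Why: Base-free acid chloride formation (no ketene, so no racemisation) is followed by Friedel–Crafts C-acylation of the electron-rich triol at one of its two equivalent free positions; the chelated ortho-hydroxy ketone resists a second acylation and the α-stereocentre is not touched.

Step 3
Reactants: 5 (2R)-2-methyl-1-(2,4,6-trihydroxy-3-methylphenyl)butan-1-one; 6 prenyl bromide (1-bromo-3-methylbut-2-ene, 2.2 equiv)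
Product: 8 3,5-dihydroxy-4-methyl-2-[(2R)-2-methylbutanoyl]-6,6-bis(3-methylbut-2-en-1-yl)cyclohexa-2,4-dien-1-one, via mono-prenyl acylphloroglucinol 7 (not isolated)
Conditions: 6, NaOMe (3 equiv), MeOH, 0 °C to rt; aq. HCl
Reagents that add atoms: prenyl bromide 6, CC(C)=CCBr
Why: Dearomative double C-prenylation (SN2 alkylation of the phloroglucinol anion, C-selective in methanol) puts the first prenyl group on the free ring carbon and the second on the same carbon, which creates the prochiral gem-diprenyl centre; the isomer alkylated at the methyl-bearing carbon is the main by-product (about 30% of 8 expected), and the side-chain centre is safe because the substrate reacts as its enolate.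

Step 4
Reactants: 8 3,5-dihydroxy-4-methyl-2-[(2R)-2-methylbutanoyl]-6,6-bis(3-methylbut-2-en-1-yl)cyclohexa-2,4-dien-1-one
Product: 10 (1S,5S,7S)-2-hydroxy-7-(2-hydroxypropan-2-yl)-1-methyl-3-[(2R)-2-methylbutanoyl]-5-(3-methylbut-2-en-1-yl)bicyclo[3.2.1]oct-2-ene-4,8-dione (target CNP0201042.1), via (6S,2'S)-monoepoxide 9 (not isolated)
Conditions: peptide P (10 mol %), DIC (1.05 equiv), 30% aq. H2O2 (1.2 equiv), DMAP (10 mol %), PhMe, −10 °C; then Et3N (1.2 equiv), MeOH, 40 °C; aq. citric acid
Reagents that add atoms: hydrogen peroxide, OO
Why: Proposed new method: an aspartyl β-turn peptide, turned over as its side-chain peracid by DIC/H2O2, is used to distinguish the two diastereotopic prenyl groups of a gem-diprenyl β-triketone. In 8 the free acidic C5–OH enol (H-bond donor) and the C1=O (acceptor) flank C6 on opposite sides, so two-point H-bonding should dock the planar ring in one orientation on the chiral peptide, and the peracid then reaches only the prenyl group on one ring face and only one olefin face (butterfly oxygen transfer) to give (6S,2'S)-9. Mono-epoxides formed on the other prenyl group still carry the fast-reacting one and are drained to bis-epoxide, which raises the purity of 9. Et3N/MeOH then gives the H-bonded enolate, whose methyl-bearing carbon C4 opens the oxirane at its CH carbon in a 5-(enolexo)-exo-tet SN2 step with inversion. The bridge can only form on the ring face that carries the oxirane arm, so C6 of 9 fixes both bridgeheads (C1 and C5 of 10), and the (S)-oxirane carbon becomes C7 (S) with the CMe2OH group exo, syn to the C8 carbonyl. The closest known reaction types are hydroxyl- or carbamate-directed aspartyl-peracid peptide epoxidation, the Sharpless desymmetrisation of divinyl carbinols, and biomimetic enolate opening of epoxides.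

**Compound list**
1 | tiglic acid, (E)-2-methylbut-2-enoic acid | C/C=C(\C)C(=O)O | starting material
2 | (R)-2-methylbutanoic acid | CC[C@@H](C)C(=O)O | intermediate
3 | 2-methylphloroglucinol (2-methylbenzene-1,3,5-triol) | Cc1c(O)cc(O)cc1O | starting material
4 | (R)-2-methylbutanoyl chloride | CC[C@@H](C)C(=O)Cl | intermediate
5 | (2R)-2-methyl-1-(2,4,6-trihydroxy-3-methylphenyl)butan-1-one | CC[C@@H](C)C(=O)c1c(O)cc(O)c(C)c1O | intermediate
6 | prenyl bromide (1-bromo-3-methylbut-2-ene) | CC(C)=CCBr | starting material
7 | (2R)-2-methyl-1-[2,4,6-trihydroxy-3-methyl-5-(3-methylbut-2-en-1-yl)phenyl]butan-1-one | CC[C@@H](C)C(=O)c1c(O)c(C)c(O)c(CC=C(C)C)c1O | intermediate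
8 | 3,5-dihydroxy-4-methyl-2-[(2R)-2-methylbutanoyl]-6,6-bis(3-methylbut-2-en-1-yl)cyclohexa-2,4-dien-1-one | CC[C@@H](C)C(=O)C1=C(O)C(C)=C(O)C(CC=C(C)C)(CC=C(C)C)C1=O | intermediate
9 | (6S)-6-{[(2S)-3,3-dimethyloxiran-2-yl]methyl}-3,5-dihydroxy-4-methyl-2-[(2R)-2-methylbutanoyl]-6-(3-methylbut-2-en-1-yl)cyclohexa-2,4-dien-1-one | CC[C@@H](C)C(=O)C1=C(O)C(C)=C(O)[C@](CC=C(C)C)(C[C@@H]2OC2(C)C)C1=O | intermediate
10 | (1S,5S,7S)-2-hydroxy-7-(2-hydroxypropan-2-yl)-1-methyl-3-[(2R)-2-methylbutanoyl]-5-(3-methylbut-2-en-1-yl)bicyclo[3.2.1]oct-2-ene-4,8-dione, 7-exo | CC[C@@H](C)C(=O)C1=C(O)[C@@]2(C)C(=O)[C@](CC=C(C)C)(C[C@@H]2C(C)(C)O)C1=O | target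

**Totals**
Total step count: 4. Longest linear sequence: 4 steps (1 → 2 → 5 → 8 → 10).

**Three steps most likely to fail**

Step 4 (the proposed new step, highest risk). The peptide may not separate the two prenyl groups. The acidic enol may also be hydroxylated at C4, react with DIC, or close through oxygen to a dihydrofuran instead of through carbon. The fallback uses known chemistry, sets out from 8 and comes back at 10. It is a Shi epoxidation with the enantiomer of the Shi ketone (made from L-sorbose, 30 mol %), KHSO5 (as 2KHSO5·KHSO4·K2SO4, 1.0 equiv), K2CO3 buffer, MeCN/dimethoxymethane/H2O, 0 °C. This ketone should give the (S)-oxirane but cannot choose between the prenyl groups, so 9 forms about 1:1 with its C6 epimer, the (6R,2'S)-monoepoxide F1. Et3N/MeOH at 40 °C closes both: 9 gives 10, and F1 gives the 7-endo diastereomer F2 with mirror-image bridgeheads. F2 is a diastereomer of 10 and is removed by chromatography, so at best about half of the material reaches 10.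

Step 3. The second alkylation also goes to the methyl-bearing carbon and to oxygen, and 5 can be over-alkylated. The fallback sets out from 5 and comes back at 8. One equivalent of 6 in aq. KOH at 0 °C gives the aromatic mono-C-prenyl compound 7, which is now isolated. The second prenyl group is then added by a Tsuji–Trost allylation: Pd(PPh3)4 (5 mol %, zerovalent palladium), prenyl acetate, Et3N, THF, 40 °C. The soft π-prenyl electrophile is attacked at its CH2 end, and the ratio of attack at the two ring carbons can be tuned by the phosphine; whether this improves on the bromide alkylation is not established.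

Step 2. Losses may come from O-acylation or over-acylation of the free triol, and from partial racemisation under AlCl3. The fallback sets out from 4 (made from 2 as in step 2) and comes back at 5. Friedel–Crafts acylation of commercial 1,3,5-trimethoxy-2-methylbenzene with 4 (AlCl3, CH2Cl2, −10 °C) gives (2R)-2-methyl-1-(2,4,6-trimethoxy-3-methylphenyl)butan-1-one F3. BBr3 (CH2Cl2, −78 °C to rt) then removes the three methyl groups to give 5.

**Further compounds**
F1 | step 4 | (6R)-6-{[(2S)-3,3-dimethyloxiran-2-yl]methyl}-3,5-dihydroxy-4-methyl-2-[(2R)-2-methylbutanoyl]-6-(3-methylbut-2-en-1-yl)cyclohexa-2,4-dien-1-one | CC[C@@H](C)C(=O)C1=C(O)C(C)=C(O)[C@@](CC=C(C)C)(C[C@@H]2OC2(C)C)C1=O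
F2 | step 4 | (1R,5R,7S)-2-hydroxy-7-(2-hydroxypropan-2-yl)-1-methyl-3-[(2R)-2-methylbutanoyl]-5-(3-methylbut-2-en-1-yl)bicyclo[3.2.1]oct-2-ene-4,8-dione, 7-endo | CC[C@@H](C)C(=O)C1=C(O)[C@]2(C)C(=O)[C@@](CC=C(C)C)(C[C@@H]2C(C)(C)O)C1=O
F0 | step 3 | none | none
F3 | step 2 | (2R)-2-methyl-1-(2,4,6-trimethoxy-3-methylphenyl)butan-1-one | CC[C@@H](C)C(=O)c1c(OC)cc(OC)c(C)c1OC
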